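Atoms carry eremophilane numbers (ring A: C1–C5 and C10; ring B: C5–C10; isopropenyl C11–C13). Ring B is closed last, at C6–C7. C7 is the α-carbon of the C8 ketone and carries the isopropenyl group, so the target is a β,γ-unsaturated ketone. Its conjugated isomer, the enone C8(=O)–C7H=C11Me2, is a latent C7 nucleophile. γ-Deprotonation gives the extended enolate, whose α-carbon C7 displaces iodide from the neopentyl carbon C6 on the quaternary C5 of ring A. One operation forms ring B, the C7 stereocentre and the isopropenyl group, with C8 already a ketone. The precursor is a monocyclic ring A iodide carrying the silyloxy enone chain on C10.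

Key step: step 14

Remark on the chemistry: β is the face of ring A that carries the C5 methyl (C14), and C15 is the methyl on C4. The target is taken as (3R,4R,5R,7S,9S,10R). The CBS reduction in step 1 is assumed to follow the usual model (alkenyl side as the large group); the enantiomeric catalyst would be used if the opposite sense were found.

Step 1
Reactants: 1 2-methylcyclohex-2-en-1-one
Product: 2 (S)-2-methylcyclohex-2-en-1-ol
Conditions: (R)-2-methyl-CBS-oxazaborolidine (10 mol %), BH3·SMe2, THF, –20 °C
Reagents that add atoms: none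
Why: Corey–Bakshi–Shibata reduction should deliver hydride 1,2 to one carbonyl face and set the carbinol centre (later C4), which is the only source of absolute configuration.

Step 2
Reactants: 2 (S)-2-methylcyclohex-2-en-1-ol; 3 propargyl bromide
Product: 4 (S)-2-methylcyclohex-2-en-1-yl prop-2-yn-1-yl ether
Conditions: NaH, THF/DMF, 0 → 23 °C
Reagents that add atoms: none
Why: Williamson etherification of the allylic alkoxide with a reactive primary bromide leaves the stereocentre untouched.

Step 3
Reactants: 4 (S)-2-methylcyclohex-2-en-1-yl prop-2-yn-1-yl ether; 5 acetone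
Product: 8 (1S)-4-methyl-1-[(1R)-2-methylcyclohex-2-en-1-yl]pent-2-yne-1,4-diol, via dilithiated propargyl ether 6 (not isolated), via rearranged dilithium alkoxide acetylide 7 (not isolated)
Conditions: n-BuLi (2.5 equiv), THF, –78 → –30 °C; then acetone, –78 → 0 °C; aq NH4Cl
Reagents that add atoms: none
Why: [2,3]-Wittig rearrangement of the propargylic carbanion should form C9–C10 on the face of the departing oxygen (sets C10) with the alkynyl group exo in the envelope transition state of the cis-locked ring alkene (sets C9), and the acetylide then adds to acetone.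

Step 4
Reactants: 8 (1S)-4-methyl-1-[(1R)-2-methylcyclohex-2-en-1-yl]pent-2-yne-1,4-diol
Product: 9 (5S)-5-(tert-butyldimethylsilyloxy)-2-methyl-5-[(1R)-2-methylcyclohex-2-en-1-yl]pent-3-yn-2-ol
Conditions: TBSCl, imidazole, DMF, 0 → 23 °C
Reagents that add atoms: tert-butyldimethylsilyl chloride CC(C)(C)[Si](C)(C)Cl
Why: Silylation should be selective for the secondary propargylic alcohol (C9) over the tertiary one.

Step 5
Reactants: 9 (5S)-5-(tert-butyldimethylsilyloxy)-2-methyl-5-[(1R)-2-methylcyclohex-2-en-1-yl]pent-3-yn-2-ol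
Product: 10 (4R)-4-[(1S)-1-(tert-butyldimethylsilyloxy)-4-hydroxy-4-methylpent-2-yn-1-yl]-3-methylcyclohex-2-en-1-one
Conditions: CrO3, 3,5-dimethylpyrazole, CH2Cl2, –20 °C
Reagents that add atoms: chromium trioxide O=[Cr](=O)=O
Why: Allylic oxidation with the hexavalent chromium–pyrazole complex should occur at the ring methylene C3 next to the less substituted alkene carbon and give the C3 enone without touching C9 or C10.

Step 6
Reactants: 10 (4R)-4-[(1S)-1-(tert-butyldimethylsilyloxy)-4-hydroxy-4-methylpent-2-yn-1-yl]-3-methylcyclohex-2-en-1-one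
Product: 11 C3 trimethylsilyl enol ether of the 5β-methyl-5α-vinyl ring A ketone, with C9 OTBS and C11 OSiMe3 on the C10β side chain
Conditions: CH2=CHMgBr, CuBr·SMe2 (20 mol %), TMSCl, THF, –78 °C; then Et3N
Reagents that add atoms: vinylmagnesium bromide C=C[Mg]Br; chlorotrimethylsilane C[Si](C)(C)Cl
Why: Chlorosilane-accelerated conjugate addition of the vinyl cuprate (monovalent copper) should occur anti to the C10 side chain, creating the quaternary C5 (vinyl α, methyl β) and a regiodefined silyl enol ether, while excess TMSCl caps the tertiary alkoxide.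

Step 7
Reactants: 11 C3 trimethylsilyl enol ether of the 5β-methyl-5α-vinyl ring A ketone
Product: 15 4-methylene-3-oxo ring A ketone (5β-methyl, 5α-vinyl, C10β side chain with C9 OTBS and free tertiary OH), via Mannich base 12 (not isolated), via methiodide 13 (not isolated), via silylated enone 14 (not isolated)
Conditions: CH2=NMe2+ I– (Eschenmoser's salt), CH2Cl2, 23 °C; MeI; aq NaHCO3; then 0.5 M HCl, THF, 0 °C
Reagents that add atoms: Eschenmoser's salt C=[N+](C)C.[I-]
Why: Mannich reaction of the silyl enol ether at C4, quaternization and β-elimination should give the exocyclic enone (C15 as methylene), and the brief acid wash cleaves only the tertiary trimethylsilyl ether.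

Step 8
Reactants: 15 4-methylene-3-oxo ring A ketone
Product: 17 4β,5β-dimethyl-5α-vinyl-3-oxo ring A ketone, via lithium enolate 16 (not isolated)
Conditions: LiBH(s-Bu)3, THF, –78 °C; AcOH, –78 °C
Reagents that add atoms: none
Why: Conjugate reduction of the exocyclic enone gives the C3–C4 enolate, and kinetic axial protonation from the α face, anti to the axial C5 methyl, should set C4 with its methyl β (equatorial, cis to the C5 methyl).

Step 9
Reactants: 17 4β,5β-dimethyl-5α-vinyl-3-oxo ring A ketone
Product: 18 3α-hydroxy-4β,5β-dimethyl-5α-vinyl ring A alcohol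
Conditions: SmI2, H2O, Et3N, THF, 23 °C
Reagents that add atoms: none
Why: Single-electron (ketyl) reduction by divalent samarium, like a dissolving-metal reduction, should give the more stable equatorial 3α-alcohol without enolizing C4, because the axial epimer would be 1,3-diaxial to the C5 methyl.

Step 10
Reactants: 18 3α-hydroxy-4β,5β-dimethyl-5α-vinyl ring A alcohol; 19 angelic acid
Product: 20 3α-angelate of 18
Conditions: 19, 2,4,6-trichlorobenzoyl chloride, Et3N, toluene, 23 °C; then 18, 80 °C
Reagents that add atoms: none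
Why: Yamaguchi esterification through the mixed anhydride, without nucleophilic catalyst, should acylate the secondary alcohol with retention at C3 and without Z to E isomerization, while the tertiary alcohol stays inert.

Step 11
Reactants: 20 3α-angelate with the 5α-vinyl group
Product: 22 5α-hydroxymethyl ring A angelate (C6 alcohol), via aldehyde 21 (not isolated)
Conditions: O3, pyridine, CH2Cl2, –78 °C (Sudan Red 7B as indicator); then NaBH4, MeOH, –78 → 0 °C
Reagents that add atoms: ozone [O-][O+]=O
Why: Indicator-controlled ozonolysis should cleave the electron-rich terminal vinyl group faster than the electron-poor angelate or the alkyne, and borohydride reduces the C6 aldehyde to the neopentyl alcohol.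

Step 12
Reactants: 22 5α-hydroxymethyl ring A angelate
Product: 23 enone alcohol with the C10β side chain (9S)-CH(OTBS)–C(=O)–CH=CMe2
Conditions: Ph3PAuNTf2 (2 mol %), MeOH (1 equiv), toluene, 23 °C
Reagents that add atoms: none
Why: Meyer–Schuster rearrangement (1,3-hydroxyl shift of the tertiary propargylic alcohol through an allenol, monovalent gold catalysis) should place the carbonyl on C8 and the alkene at C7=C11.

Step 13
Reactants: 23 enone alcohol
Product: 25 neopentyl iodide (C6–I) of 23, via neopentyl triflate 24 (not isolated)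
Conditions: Tf2O, 2,6-lutidine, CH2Cl2, –78 °C; then n-Bu4NI, –78 → 23 °C
Reagents that add atoms: tetrabutylammonium iodide CCCC[N+](CCCC)(CCCC)CCCC.[I-]
Why: Triflation followed by SN2 displacement with iodide should convert the neopentyl alcohol into the iodide, since the triflate is reactive enough for substitution at C6 and the quaternary C5 rules out elimination.

Step 14
Reactants: 25 neopentyl iodide
Product: 27 (3R,4R,5R,7S,9S,10R)-3-angeloyloxy-9-(tert-butyldimethylsilyloxy)eremophil-11-en-8-one, via potassium dienolate 26 (not isolated)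
Conditions: KN(SiMe3)2 (1.05 equiv), THF, –78 → 23 °C; AcOH, –78 °C
Reagents that add atoms: none
Why: The base removes a γ-hydrogen from the s-cis enone (the only other α-hydrogen, at C9, is a hindered tertiary silyloxy methine) to give the (Z)-dienolate 26, whose α-carbon C7 displaces iodide from C6 in an intramolecular SN2 reaction, so the conjugated enone re-emerges as the β,γ-unsaturated ketone bearing the isopropenyl group. The closest known reaction type is the deconjugative α-alkylation of extended enolates, here intramolecular and onto a neopentyl-type iodide as in enolate cyclizations of terpenoid synthesis. Ring B closes in the 6-(enolendo)-exo-tet mode. The new C7 stereocentre is controlled by the chair-like transition state fixed by the equatorial C5–C6 and C10–C9 bonds of ring A: C11, cis to the enolate oxygen, becomes equatorial (7α), which is also the more stable epimer because an axial group on C7 would be 1,3-diaxial to the C5 methyl. The step needs C- over O-alkylation (both six-membered) and α- over γ-attack, which the soft iodide and the six- versus eight-membered ring should secure. About one equivalent of base and a cold acidic quench should avoid reconjugation and spare the angelate.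

Step 15
Reactants: 27 9-silyloxy eremophilenone
Product: 28 (3R,4R,5R,7S,9S,10R)-3-angeloyloxy-9-hydroxyeremophil-11-en-8-one
Conditions: HF·pyridine, pyridine, THF, 0 → 23 °C
Reagents that add atoms: none
Why: Buffered fluoride desilylation should free the C9 alcohol without base, so C7 and C9 are not epimerized and the alkene is not moved into conjugation.

Step 16
Reactants: 28 9-hydroxy eremophilenone; 29 (E)-3-methylpent-2-enoic acid
Product: 30 target, (3R,4R,5R,7S,9S,10R)-3-[(Z)-2-methylbut-2-enoyloxy]-9-[(E)-3-methylpent-2-enoyloxy]eremophil-11-en-8-one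
Conditions: 29, DCC, DMAP (10 mol %), CH2Cl2, 0 → 23 °C
Reagents that add atoms: none
Why: Steglich esterification of the α-hydroxy ketone under mild conditions should retain the E geometry of the acid and the configurations at C7 and C9.

Compound list
1 | 2-methylcyclohex-2-en-1-one | CC1=CCCCC1=O | starting material
2 | (S)-2-methylcyclohex-2-en-1-ol | CC1=CCCC[C@@H]1O | intermediate
3 | propargyl bromide (3-bromoprop-1-yne) | C#CCBr | starting material
4 | (S)-2-methylcyclohex-2-en-1-yl prop-2-yn-1-yl ether | CC1=CCCC[C@@H]1OCC#C | intermediate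
5 | acetone | CC(C)=O | starting material
6 | dilithiated propargyl ether (lithium acetylide, lithiated at the OCH carbon) | CC1=CCCC[C@@H]1O[CH-]C#[C-].[Li+].[Li+] | intermediate
7 | rearranged dilithium alkoxide acetylide, dilithium salt of (1S)-1-[(1R)-2-methylcyclohex-2-en-1-yl]prop-2-yn-1-ol | CC1=CCCC[C@H]1[C@H]([O-])C#[C-].[Li+].[Li+] | intermediate
8 | (1S)-4-methyl-1-[(1R)-2-methylcyclohex-2-en-1-yl]pent-2-yne-1,4-diol | CC1=CCCC[C@H]1[C@H](O)C#CC(C)(C)O | intermediate
9 | (5S)-5-(tert-butyldimethylsilyloxy)-2-methyl-5-[(1R)-2-methylcyclohex-2-en-1-yl]pent-3-yn-2-ol | CC1=CCCC[C@H]1[C@H](O[Si](C)(C)C(C)(C)C)C#CC(C)(C)O | intermediate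
10 | (4R)-4-[(1S)-1-(tert-butyldimethylsilyloxy)-4-hydroxy-4-methylpent-2-yn-1-yl]-3-methylcyclohex-2-en-1-one | CC1=CC(=O)CC[C@H]1[C@H](O[Si](C)(C)C(C)(C)C)C#CC(C)(C)O | intermediate
11 | C3 trimethylsilyl enol ether, 5β-methyl, 5α-vinyl, C10β side chain (1S)-1-(TBSO)-4-methyl-4-(trimethylsilyloxy)pent-2-yn-1-yl | C=C[C@]1(C)C=C(O[Si](C)(C)C)CC[C@H]1[C@H](O[Si](C)(C)C(C)(C)C)C#CC(C)(C)O[Si](C)(C)C | intermediate
12 | Mannich base, 3-oxo, 4α-(dimethylaminomethyl), otherwise as 11 | C=C[C@]1(C)[C@H](CN(C)C)C(=O)CC[C@H]1[C@H](O[Si](C)(C)C(C)(C)C)C#CC(C)(C)O[Si](C)(C)C | intermediate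
13 | methiodide of 12 | C=C[C@]1(C)[C@H](C[N+](C)(C)C)C(=O)CC[C@H]1[C@H](O[Si](C)(C)C(C)(C)C)C#CC(C)(C)O[Si](C)(C)C.[I-] | intermediate
14 | 4-methylene-3-oxo ring A ketone with C11 trimethylsilyl ether | C=C[C@]1(C)C(=C)C(=O)CC[C@H]1[C@H](O[Si](C)(C)C(C)(C)C)C#CC(C)(C)O[Si](C)(C)C | intermediate
15 | 4-methylene-3-oxo ring A ketone, 5β-methyl, 5α-vinyl, C10β side chain (1S)-1-(TBSO)-4-hydroxy-4-methylpent-2-yn-1-yl | C=C[C@]1(C)C(=C)C(=O)CC[C@H]1[C@H](O[Si](C)(C)C(C)(C)C)C#CC(C)(C)O | intermediate
16 | lithium C3–C4 enolate carrying the new C15 methyl on C4 | C=C[C@]1(C)C(C)=C([O-])CC[C@H]1[C@H](O[Si](C)(C)C(C)(C)C)C#CC(C)(C)O.[Li+] | intermediate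
17 | 3-oxo ring A ketone, 4β,5β-dimethyl, 5α-vinyl, side chain as in 15 | C=C[C@]1(C)[C@@H](C)C(=O)CC[C@H]1[C@H](O[Si](C)(C)C(C)(C)C)C#CC(C)(C)O | intermediate
18 | 3α-hydroxy ring A alcohol, 4β,5β-dimethyl, 5α-vinyl, side chain as in 15 | C=C[C@]1(C)[C@@H](C)[C@H](O)CC[C@H]1[C@H](O[Si](C)(C)C(C)(C)C)C#CC(C)(C)O | intermediate
19 | angelic acid, (Z)-2-methylbut-2-enoic acid | C/C=C(/C)C(=O)O | starting material
20 | 3α-angelate of 18 | C=C[C@]1(C)[C@@H](C)[C@H](OC(=O)/C(C)=C\C)CC[C@H]1[C@H](O[Si](C)(C)C(C)(C)C)C#CC(C)(C)O | intermediate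
21 | C6 aldehyde (5α-formyl) from ozonolysis of 20 | O=C[C@]1(C)[C@@H](C)[C@H](OC(=O)/C(C)=C\C)CC[C@H]1[C@H](O[Si](C)(C)C(C)(C)C)C#CC(C)(C)O | intermediate
22 | C6 alcohol (5α-hydroxymethyl), 3α-angelate, alkynyl diol side chain with C9 OTBS | OC[C@]1(C)[C@@H](C)[C@H](OC(=O)/C(C)=C\C)CC[C@H]1[C@H](O[Si](C)(C)C(C)(C)C)C#CC(C)(C)O | intermediate
23 | enone alcohol, C10β side chain (9S)-CH(OTBS)–C(=O)–CH=CMe2, 5α-hydroxymethyl, 3α-angelate | OC[C@]1(C)[C@@H](C)[C@H](OC(=O)/C(C)=C\C)CC[C@H]1[C@H](O[Si](C)(C)C(C)(C)C)C(=O)C=C(C)C | intermediate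
24 | C6 triflate of 23 | O=S(=O)(OC[C@]1(C)[C@@H](C)[C@H](OC(=O)/C(C)=C\C)CC[C@H]1[C@H](O[Si](C)(C)C(C)(C)C)C(=O)C=C(C)C)C(F)(F)F | intermediate
25 | C6 iodide (5α-iodomethyl) of 23 | IC[C@]1(C)[C@@H](C)[C@H](OC(=O)/C(C)=C\C)CC[C@H]1[C@H](O[Si](C)(C)C(C)(C)C)C(=O)C=C(C)C | intermediate
26 | potassium (Z)-dienolate of 25 (O–C8=C7–C11=C13) | IC[C@]1(C)[C@@H](C)[C@H](OC(=O)/C(C)=C\C)CC[C@H]1[C@H](O[Si](C)(C)C(C)(C)C)/C([O-])=C/C(C)=C.[K+] | intermediate
27 | (3R,4R,5R,7S,9S,10R)-3-angeloyloxy-9-(tert-butyldimethylsilyloxy)eremophil-11-en-8-one | C=C(C)[C@@H]1C[C@]2(C)[C@@H](C)[C@H](OC(=O)/C(C)=C\C)CC[C@H]2[C@H](O[Si](C)(C)C(C)(C)C)C1=O | intermediate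
28 | (3R,4R,5R,7S,9S,10R)-3-angeloyloxy-9-hydroxyeremophil-11-en-8-one | C=C(C)[C@@H]1C[C@]2(C)[C@@H](C)[C@H](OC(=O)/C(C)=C\C)CC[C@H]2[C@H](O)C1=O | intermediate
29 | (E)-3-methylpent-2-enoic acid | CC/C(C)=C/C(=O)O | starting material
30 | (3R,4R,5R,7S,9S,10R)-3-[(Z)-2-methylbut-2-enoyloxy]-9-[(E)-3-methylpent-2-enoyloxy]eremophil-11-en-8-one | C=C(C)[C@@H]1C[C@]2(C)[C@@H](C)[C@H](OC(=O)/C(C)=C\C)CC[C@H]2[C@H](OC(=O)/C=C(\C)CC)C1=O | target

Total step count: 16. Longest linear sequence: 16 steps (1 to 30).

Steps most likely to fail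

Step 14. The displacement at the neopentyl carbon C6 may be slow. O-alkylation to the six-membered enol ether, enolization towards C9 with loss of its configuration, or base-induced isomerization of the angelate could then compete. The fallback sets out from alcohol 23 and replaces alkylation by aldol condensation and conjugate reduction. Oxidation with Dess–Martin periodinane should give keto aldehyde F1. KN(SiMe3)2 (THF, –78 °C) then closes ring B by addition of the same extended enolate, through C7, to the non-enolizable C6 aldehyde, giving aldol F2 as an epimer mixture at C6 and C7. Mesylation (MsCl, Et3N) gives mesylate F3, and DBU eliminates to the cross-conjugated dienone F4. Conjugate reduction with [(Ph3P)CuH]6 (hydride to C6) and kinetic protonation of the dienolate at C7 should return the route at 27.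

Step 5. Hydrogen abstraction may be unselective (C10–H, the C14 methyl or the propargylic C9–H), or the side chain may be over-oxidized. The fallback sets out from 9 and moves the oxygen in by epoxide chemistry. mCPBA should give the 4,5-epoxide F5 from the α face. Ring opening at the less hindered C4 with PhSeNa (from (PhSe)2 and NaBH4) gives hydroxy selenide F6. Oxidation with H2O2 and selenoxide elimination towards C3 gives the tertiary allylic alcohol F7. Oxidative 1,3-transposition with pyridinium chlorochromate (C5H5NH[CrO3Cl]) should return the route at enone 10.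

Step 9. Facial selectivity of the ketone reduction may be poor, or ketyl dimerization may intervene. The fallback sets out from 17 and uses inversion instead of direct equatorial delivery. LiBH(s-Bu)3 attacks from the open α face and should give the axial 3β-alcohol F8. Mitsunobu esterification with angelic acid 19 (PPh3, DIAD) then inverts C3 and gives the 3α-angelate directly, rejoining the route at 20.

Further compounds
F1 | step 14 | keto aldehyde, 5α-formyl analogue of 23 | O=C[C@]1(C)[C@@H](C)[C@H](OC(=O)/C(C)=C\C)CC[C@H]1[C@H](O[Si](C)(C)C(C)(C)C)C(=O)C=C(C)C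
F2 | step 14 | aldol, 6-hydroxy derivative of 27 (epimer mixture at C6 and C7) | C=C(C)C1C(O)[C@]2(C)[C@@H](C)[C@H](OC(=O)/C(C)=C\C)CC[C@H]2[C@H](O[Si](C)(C)C(C)(C)C)C1=O
F3 | step 14 | mesylate of F2 | C=C(C)C1C(OS(C)(=O)=O)[C@]2(C)[C@@H](C)[C@H](OC(=O)/C(C)=C\C)CC[C@H]2[C@H](O[Si](C)(C)C(C)(C)C)C1=O
F4 | step 14 | cross-conjugated dienone, 6,7-dehydro derivative of 27 | C=C(C)C1=C[C@]2(C)[C@@H](C)[C@H](OC(=O)/C(C)=C\C)CC[C@H]2[C@H](O[Si](C)(C)C(C)(C)C)C1=O
F5 | step 5 | 4α,5α-epoxide of 9 | O3[C@]1(C)[C@H]3CCC[C@H]1[C@H](O[Si](C)(C)C(C)(C)C)C#CC(C)(C)O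
F6 | step 5 | 5α-hydroxy-4β-phenylselanyl derivative from F5 | O[C@]1(C)[C@@H]([Se]c2ccccc2)CCC[C@H]1[C@H](O[Si](C)(C)C(C)(C)C)C#CC(C)(C)O
F7 | step 5 | tertiary allylic alcohol, 5α-hydroxy-5β-methyl with C3=C4 alkene | O[C@]1(C)C=CCC[C@H]1[C@H](O[Si](C)(C)C(C)(C)C)C#CC(C)(C)O
F8 | step 9 | 3β-hydroxy (axial) epimer of 18 | C=C[C@]1(C)[C@@H](C)[C@@H](O)CC[C@H]1[C@H](O[Si](C)(C)C(C)(C)C)C#CC(C)(C)O
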